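**Retrosynthetic overview**

1. Target ⇒ both dihydrofuran rings opened at O1–C2, giving a nona-O-methyl bis(1,2,2-triarylethanol). Forward, one BBr3 operation closes both rings (C2 and C2′ trans to the preset C3 and C3′) and removes every methyl group.
2. Bis-carbinol ⇒ dialdehyde + two equivalents of 4-MeOC6H4MgBr; dialdehyde ⇒ bis(nitroalkane) by a double Nef reaction.
3. C3 and C3′ ⇒ two rhodium-catalysed enantioselective conjugate arylations of 2,6-dimethoxy-β-nitrostyrenes, run with the two antipodes of one diene ligand. This is what places an (R,R) ring next to an (S,S) ring.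
4. Both nitrostyrenes ⇒ one aldehyde, 4-bromo-2,6-dimethoxybenzaldehyde (Henry condensation; Heck reaction for the styryl arm; borylation turns the first adduct into the aryl donor of the second arylation).
5. Ring order: no heterocycle is made before the end; the two dihydrobenzofurans form together in the last operation.

Assumption: 4-bromo-2,6-dimethoxybenzaldehyde is bought as a catalogue building block.
Assumption: (R,R)-Ph-bod [(1R,4R)-2,5-diphenylbicyclo[2.2.2]octa-2,5-diene] is taken to deliver aryl to the Si face of the nitroalkene β-carbon; if a test run shows the opposite sense, the two ligand antipodes are exchanged between steps 2 and 6 and nothing else changes.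

**Route**

Step 1
Reactants: 1 4-bromo-2,6-dimethoxybenzaldehyde
Product: 2 5-bromo-1,3-dimethoxy-2-[(E)-2-nitroethenyl]benzene
Conditions: MeNO2 (solvent), NH4OAc (0.5 equiv), 95 °C
Reagents that add atoms: nitromethane, C[N+](=O)[O-]
Why: Henry (nitroaldol) condensation with in situ dehydration gives the conjugated (E)-nitroalkene as the thermodynamic isomer, and no stereocentre is formed.

Step 2
Reactants: 2 5-bromo-1,3-dimethoxy-2-[(E)-2-nitroethenyl]benzene; 3 (3,5-dimethoxyphenyl)boronic acid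
Product: 4 5-bromo-2-[(1S)-1-(3,5-dimethoxyphenyl)-2-nitroethyl]-1,3-dimethoxybenzene
Conditions: [RhCl(C2H4)2]2 (2.5 mol%), (R,R)-Ph-bod (5.5 mol%), KOH (0.2 equiv), dioxane/H2O 10:1, 50 °C
Reagents that add atoms: none
Why: Hayashi–Miyaura conjugate addition, in which the aryl–rhodium complex of the chiral diene inserts the nitroalkene from the Si face of the β-carbon and protonation of the rhodium nitronate releases the (S)-configured diarylmethine, the aryl bromide being inert to monovalent rhodium.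

Step 3
Reactants: 4 5-bromo-2-[(1S)-1-(3,5-dimethoxyphenyl)-2-nitroethyl]-1,3-dimethoxybenzene
Product: 5 2-{4-[(1S)-1-(3,5-dimethoxyphenyl)-2-nitroethyl]-3,5-dimethoxyphenyl}-4,4,5,5-tetramethyl-1,3,2-dioxaborolane
Conditions: B2pin2 (1.2 equiv), PdCl2(dppf) (3 mol%), KOAc (3 equiv), 1,4-dioxane, 85 °C
Reagents that add atoms: bis(pinacolato)diboron, CC1(C)OB(OC1(C)C)B1OC(C)(C)C(C)(C)O1
Why: Miyaura borylation exchanges the unhindered aryl bromide for a boronate under a base too weak to engage the primary nitroalkane, and the benzylic stereocentre is not deprotonated by acetate and is untouched.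

Step 4
Reactants: 1 4-bromo-2,6-dimethoxybenzaldehyde; 6 1-ethenyl-4-methoxybenzene
Product: 7 2,6-dimethoxy-4-[(E)-2-(4-methoxyphenyl)ethenyl]benzaldehyde
Conditions: Pd(OAc)2 (2 mol%), P(o-tol)3 (6 mol%), Et3N (2 equiv), DMF, 100 °C
Reagents that add atoms: none
Why: Mizoroki–Heck reaction of the aldehyde-activated aryl bromide with the styrene gives the (E)-stilbene through syn-insertion and syn-β-hydride elimination, the aldehyde being a spectator.

Step 5
Reactants: 7 2,6-dimethoxy-4-[(E)-2-(4-methoxyphenyl)ethenyl]benzaldehyde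
Product: 8 1,3-dimethoxy-5-[(E)-2-(4-methoxyphenyl)ethenyl]-2-[(E)-2-nitroethenyl]benzene
Conditions: MeNO2 (solvent), NH4OAc (0.5 equiv), 95 °C
Reagents that add atoms: nitromethane, C[N+](=O)[O-]
Why: Henry condensation/dehydration as in step 1 gives the (E)-nitroalkene while the stilbene is unaffected.

Step 6
Reactants: 8 1,3-dimethoxy-5-[(E)-2-(4-methoxyphenyl)ethenyl]-2-[(E)-2-nitroethenyl]benzene; 5 2-{4-[(1S)-1-(3,5-dimethoxyphenyl)-2-nitroethyl]-3,5-dimethoxyphenyl}-4,4,5,5-tetramethyl-1,3,2-dioxaborolane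
Product: 9 2-[(1R)-1-{4-[(1S)-1-(3,5-dimethoxyphenyl)-2-nitroethyl]-3,5-dimethoxyphenyl}-2-nitroethyl]-1,3-dimethoxy-5-[(E)-2-(4-methoxyphenyl)ethenyl]benzene
Conditions: [RhCl(C2H4)2]2 (3 mol%), (S,S)-Ph-bod (6.5 mol%), KOH (0.2 equiv), dioxane/H2O 10:1, 60 °C
Reagents that add atoms: none
Why: A second Hayashi–Miyaura addition with the antipodal ligand delivers the aryl group of the boronate to the Re face of the nitroalkene and sets the new centre (R) under pure catalyst control, the existing (S) centre being remote and the unactivated stilbene not inserting.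

Step 7
Reactants: 9 2-[(1R)-1-{4-[(1S)-1-(3,5-dimethoxyphenyl)-2-nitroethyl]-3,5-dimethoxyphenyl}-2-nitroethyl]-1,3-dimethoxy-5-[(E)-2-(4-methoxyphenyl)ethenyl]benzene
Product: 11 (2R)-2-{2,6-dimethoxy-4-[(E)-2-(4-methoxyphenyl)ethenyl]phenyl}-2-{4-[(1S)-1-(3,5-dimethoxyphenyl)-2-oxoethyl]-3,5-dimethoxyphenyl}acetaldehyde, via disodium bis-nitronate 10 (not isolated)
Conditions: NaOMe (2.2 equiv), MeOH/THF, 0 °C; then aq TiCl3 (9 equiv), NH4OAc buffer (pH 5), 0 °C to rt
Reagents that add atoms: water, O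
Why: Reductive Nef reaction (McMurry variant), in which trivalent titanium reduces each nitronate to the imine that hydrolyses to the aldehyde near neutral pH, so the adjacent diarylmethine centres, whose enolisation is disfavoured by the twisted 2,6-dimethoxyaryl group, are retained.

Step 8
Reactants: 11 (2R)-2-{2,6-dimethoxy-4-[(E)-2-(4-methoxyphenyl)ethenyl]phenyl}-2-{4-[(1S)-1-(3,5-dimethoxyphenyl)-2-oxoethyl]-3,5-dimethoxyphenyl}acetaldehyde; 12 (4-methoxyphenyl)magnesium bromide (two equivalents are incorporated, one per aldehyde)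
Product: 13 (2R)-2-{2,6-dimethoxy-4-[(E)-2-(4-methoxyphenyl)ethenyl]phenyl}-2-{4-[(1S)-1-(3,5-dimethoxyphenyl)-2-hydroxy-2-(4-methoxyphenyl)ethyl]-3,5-dimethoxyphenyl}-1-(4-methoxyphenyl)ethan-1-ol (both carbinol centres as epimer mixtures)
Conditions: 4-MeOC6H4MgBr (3 equiv), THF, −78 °C; aq NH4Cl
Reagents that add atoms: (4-methoxyphenyl)magnesium bromide (second equivalent of 12), COc1ccc([Mg]Br)cc1
Why: Twofold Grignard 1,2-addition, one equivalent of 12 per aldehyde, in which the two new carbinol centres form unselectively but are reset in step 9, and the low temperature suppresses enolisation of the aldehydes so that the diarylmethine centres are kept.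

Step 9
Reactants: 13 (2R)-2-{2,6-dimethoxy-4-[(E)-2-(4-methoxyphenyl)ethenyl]phenyl}-2-{4-[(1S)-1-(3,5-dimethoxyphenyl)-2-hydroxy-2-(4-methoxyphenyl)ethyl]-3,5-dimethoxyphenyl}-1-(4-methoxyphenyl)ethan-1-ol
Product: 15 5-[(2S,3S)-4-hydroxy-6-{(2R,3R)-4-hydroxy-2-(4-hydroxyphenyl)-6-[(E)-2-(4-hydroxyphenyl)ethenyl]-2,3-dihydro-1-benzofuran-3-yl}-2-(4-hydroxyphenyl)-2,3-dihydro-1-benzofuran-3-yl]benzene-1,3-diol, via bis(benzylic bromide) 14 (not isolated)
Conditions: BBr3 (25 equiv), CH2Cl2, −78 °C to rt; MeOH, then aq NaHCO3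
Reagents that add atoms: none
Why: Lewis-acid ether cleavage combined with a double demethylative cyclodehydration, in which BBr3 ionises each p-anisyl carbinol through its benzylic bromide, a flanking ortho-methoxy oxygen closes the five-membered ring with loss of MeBr anti to the C3 aryl group, reversible C2–O ionisation funnels both rings to the trans isomers so that C2 (R) and C2′ (S) follow from the preset C3 (R) and C3′ (S), and the same reagent cleaves the seven remaining methyl ethers.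

**Compound list**

1 | 4-bromo-2,6-dimethoxybenzaldehyde | COc1cc(Br)cc(OC)c1C=O | starting material
2 | 5-bromo-1,3-dimethoxy-2-[(E)-2-nitroethenyl]benzene | COc1cc(Br)cc(OC)c1/C=C/[N+](=O)[O-] | intermediate
3 | (3,5-dimethoxyphenyl)boronic acid | COc1cc(OC)cc(B(O)O)c1 | starting material
4 | 5-bromo-2-[(1S)-1-(3,5-dimethoxyphenyl)-2-nitroethyl]-1,3-dimethoxybenzene | [O-][N+](=O)C[C@H](c1c(OC)cc(Br)cc1OC)c1cc(OC)cc(OC)c1 | intermediate
5 | 2-{4-[(1S)-1-(3,5-dimethoxyphenyl)-2-nitroethyl]-3,5-dimethoxyphenyl}-4,4,5,5-tetramethyl-1,3,2-dioxaborolane | [O-][N+](=O)C[C@H](c1c(OC)cc(B2OC(C)(C)C(C)(C)O2)cc1OC)c1cc(OC)cc(OC)c1 | intermediate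
6 | 1-ethenyl-4-methoxybenzene (4-methoxystyrene) | C=Cc1ccc(OC)cc1 | starting material
7 | 2,6-dimethoxy-4-[(E)-2-(4-methoxyphenyl)ethenyl]benzaldehyde | COc1cc(/C=C/c2ccc(OC)cc2)cc(OC)c1C=O | intermediate
8 | 1,3-dimethoxy-5-[(E)-2-(4-methoxyphenyl)ethenyl]-2-[(E)-2-nitroethenyl]benzene | COc1cc(/C=C/c2ccc(OC)cc2)cc(OC)c1/C=C/[N+](=O)[O-] | intermediate
9 | 2-[(1R)-1-{4-[(1S)-1-(3,5-dimethoxyphenyl)-2-nitroethyl]-3,5-dimethoxyphenyl}-2-nitroethyl]-1,3-dimethoxy-5-[(E)-2-(4-methoxyphenyl)ethenyl]benzene | [O-][N+](=O)C[C@@H](c1c(OC)cc(/C=C/c2ccc(OC)cc2)cc1OC)c1cc(OC)c([C@@H](C[N+](=O)[O-])c2cc(OC)cc(OC)c2)c(OC)c1 | intermediate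
10 | disodium bis-nitronate of 9 (both CH2NO2 groups as CH=NO2Na; (R) and (S) diarylmethine centres unchanged) | [Na+].[Na+].[O-][N+]([O-])=C[C@@H](c1c(OC)cc(/C=C/c2ccc(OC)cc2)cc1OC)c1cc(OC)c([C@@H](C=[N+]([O-])[O-])c2cc(OC)cc(OC)c2)c(OC)c1 | intermediate
11 | (2R)-2-{2,6-dimethoxy-4-[(E)-2-(4-methoxyphenyl)ethenyl]phenyl}-2-{4-[(1S)-1-(3,5-dimethoxyphenyl)-2-oxoethyl]-3,5-dimethoxyphenyl}acetaldehyde | O=C[C@@H](c1c(OC)cc(/C=C/c2ccc(OC)cc2)cc1OC)c1cc(OC)c([C@@H](C=O)c2cc(OC)cc(OC)c2)c(OC)c1 | intermediate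
12 | (4-methoxyphenyl)magnesium bromide | COc1ccc([Mg]Br)cc1 | starting material
13 | (2R)-2-{2,6-dimethoxy-4-[(E)-2-(4-methoxyphenyl)ethenyl]phenyl}-2-{4-[(1S)-1-(3,5-dimethoxyphenyl)-2-hydroxy-2-(4-methoxyphenyl)ethyl]-3,5-dimethoxyphenyl}-1-(4-methoxyphenyl)ethan-1-ol (both carbinol centres as epimer mixtures) | OC(c1ccc(OC)cc1)[C@@H](c1c(OC)cc(/C=C/c2ccc(OC)cc2)cc1OC)c1cc(OC)c([C@@H](C(O)c2ccc(OC)cc2)c2cc(OC)cc(OC)c2)c(OC)c1 | intermediate
14 | bis(benzylic bromide) of 13 (both carbinol OH replaced by Br, bromide-bearing centres undefined) | BrC(c1ccc(OC)cc1)[C@@H](c1c(OC)cc(/C=C/c2ccc(OC)cc2)cc1OC)c1cc(OC)c([C@@H](C(Br)c2ccc(OC)cc2)c2cc(OC)cc(OC)c2)c(OC)c1 | intermediate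
15 | 5-[(2S,3S)-4-hydroxy-6-{(2R,3R)-4-hydroxy-2-(4-hydroxyphenyl)-6-[(E)-2-(4-hydroxyphenyl)ethenyl]-2,3-dihydro-1-benzofuran-3-yl}-2-(4-hydroxyphenyl)-2,3-dihydro-1-benzofuran-3-yl]benzene-1,3-diol (CNP0248228.3) | Oc1ccc(/C=C/c2cc(O)c3c(c2)O[C@@H](c2ccc(O)cc2)[C@@H]3c2cc(O)c3c(c2)O[C@H](c2ccc(O)cc2)[C@H]3c2cc(O)cc(O)c2)cc1 | target

**Step count and risks**

Total step count: 9.
Longest linear sequence: 7 (steps 1, 2, 3, 6, 7, 8, 9 from compound 1; the second arm, steps 4 and 5, joins at step 6).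

Steps most likely to fail:

Step 9. The benzylic cation at C2 can suffer a 1,2-hydride shift from C3 (which would destroy the preset centre), and ninefold demethylation of a sensitive polyphenol can be incomplete or destructive. The fallback sets out from 13 and returns at 15 by separating ring closure from deprotection. Compound 13 is ionised under Brønsted acid catalysis (TfOH 10 mol%, (CF3)2CHOH, 0 °C), where the ortho-methoxy oxygens capture the benzylic cations and lose their methyl groups as methanol. This gives the heptamethyl ether of the target, (2R,3R)-3-[(2S,3S)-3-(3,5-dimethoxyphenyl)-4-methoxy-2-(4-methoxyphenyl)-2,3-dihydro-1-benzofuran-6-yl]-4-methoxy-2-(4-methoxyphenyl)-6-[(E)-2-(4-methoxyphenyl)ethenyl]-2,3-dihydro-1-benzofuran F1. F1 can be purified and checked for ring configuration before it is demethylated (BBr3, CH2Cl2, −40 to 0 °C, or AlCl3 with EtSH) to 15.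

Step 7. The α,α-diaryl acetaldehydes can enolise during the Nef reaction and erode C3 and C3′, and a double Nef reaction on primary nitro groups can stall at the nitronate stage. The fallback sets out from 9 and returns at 11 by stopping the reduction at the oxime and releasing the aldehydes by exchange. SnCl2·2H2O with PhSH and Et3N in MeCN at rt (a divalent tin thiolate complex as the reductant) takes each primary nitro group only as far as the aldoxime. This gives the bis-oxime N-[(2R)-2-{2,6-dimethoxy-4-[(E)-2-(4-methoxyphenyl)ethenyl]phenyl}-2-{4-[(1S)-1-(3,5-dimethoxyphenyl)-2-(hydroxyimino)ethyl]-3,5-dimethoxyphenyl}ethylidene]hydroxylamine F2 (oxime geometries undefined). Exchange of the two hydroxyimino groups of F2 onto formaldehyde (paraformaldehyde, Amberlyst 15, acetone/H2O, rt) then frees both aldehydes under mildly acidic conditions and gives 11.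

Step 6 (the same concern applies to step 2). The aryl–rhodium species may insert the di-ortho-substituted nitroalkene slowly or with low selectivity.

**Further compounds**

F1 | step 9 | (2R,3R)-3-[(2S,3S)-3-(3,5-dimethoxyphenyl)-4-methoxy-2-(4-methoxyphenyl)-2,3-dihydro-1-benzofuran-6-yl]-4-methoxy-2-(4-methoxyphenyl)-6-[(E)-2-(4-methoxyphenyl)ethenyl]-2,3-dihydro-1-benzofuran | COc1ccc(/C=C/c2cc(OC)c3c(c2)O[C@@H](c2ccc(OC)cc2)[C@@H]3c2cc(OC)c3c(c2)O[C@H](c2ccc(OC)cc2)[C@H]3c2cc(OC)cc(OC)c2)cc1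
F2 | step 7 | N-[(2R)-2-{2,6-dimethoxy-4-[(E)-2-(4-methoxyphenyl)ethenyl]phenyl}-2-{4-[(1S)-1-(3,5-dimethoxyphenyl)-2-(hydroxyimino)ethyl]-3,5-dimethoxyphenyl}ethylidene]hydroxylamine (oxime geometries undefined) | ON=C[C@@H](c1c(OC)cc(/C=C/c2ccc(OC)cc2)cc1OC)c1cc(OC)c([C@@H](C=NO)c2cc(OC)cc(OC)c2)c(OC)c1
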